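**Strategy.** The pyran ring (ring C) is disconnected at C2–C3. Because C2 carries both the ring oxygen O1 and ring B, the O1–C2–ring B unit is a ring-B benzoate of the ring-A phenol in disguise, and C4–C3 is an ortho-allyl group. The key step is a titanium-mediated ester–olefin metathesis: the ester carbonyl carbon (future C2) and the internal allyl carbon (future C3) are joined as the C2=C3 enol ether of a 4H-chromene in one operation. Its precursor is a plain aryl ester of a protected gallic acid with 2-allyl-3,5-bis(benzyloxy)phenol. Reagent-controlled asymmetric hydroboration then sets both stereocentres (2,3-trans), followed by 3'-O-galloylation and global hydrogenolysis.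

Key step: step 7

Remark: positions 3' and 5' of ring B are equivalent by rotation about the C1'–C2 bond, so one meta-hydroxyl of the pyrogallol ring has to be distinguished from the other two. 3,4,5-Tris(benzyloxy)benzoyl chloride, Cp2Ti(μ-Cl)(μ-CH2)AlMe2 and the TMEDA adduct of monoisopinocampheylborane are taken as purchasable.

Step 1
Reactants: 1 3,5-bis(benzyloxy)phenol; 2 allyl bromide
Product: 3 1-(allyloxy)-3,5-bis(benzyloxy)benzene
Conditions: K2CO3, acetone, reflux
Reagents that add atoms: allyl bromide (2), C=CCBr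
Why: Williamson ether synthesis, the phenoxide displacing the allylic bromide by SN2.

Step 2
Reactants: 3 1-(allyloxy)-3,5-bis(benzyloxy)benzene
Product: 4 2-allyl-3,5-bis(benzyloxy)phenol
Conditions: N,N-diethylaniline, 200 °C, sealed tube
Reagents that add atoms: none
Why: Aromatic Claisen rearrangement ([3,3]-sigmatropic shift, then tautomerisation); the two ortho positions are equivalent by symmetry, so a single ortho-allyl phenol should result.

Step 3
Reactants: 5 3,4,5-trihydroxybenzaldehyde; 6 dichlorodiphenylmethane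
Product: 7 7-hydroxy-2,2-diphenyl-1,3-benzodioxole-5-carbaldehyde
Conditions: K2CO3, MeCN, rt, argon
Reagents that add atoms: dichlorodiphenylmethane (6), ClC(Cl)(c1ccccc1)c1ccccc1
Why: Double O-alkylation by the gem-dichloride closes a five-membered diaryl ketal, which can only span two adjacent hydroxyls and therefore leaves exactly one meta-hydroxyl free (the later 3'-O acylation site).

Step 4
Reactants: 7 7-hydroxy-2,2-diphenyl-1,3-benzodioxole-5-carbaldehyde; 8 chlorotriisopropylsilane
Product: 9 2,2-diphenyl-7-(triisopropylsilyloxy)-1,3-benzodioxole-5-carbaldehyde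
Conditions: imidazole, DMF, rt
Reagents that add atoms: chlorotriisopropylsilane (8), CC(C)[Si](Cl)(C(C)C)C(C)C
Why: Imidazole-promoted O-silylation of the phenol; the aryl triisopropylsilyl ether is orthogonal to benzyl ethers and the ketal and is removable with fluoride.

Step 5
Reactants: 9 2,2-diphenyl-7-(triisopropylsilyloxy)-1,3-benzodioxole-5-carbaldehyde
Product: 10 2,2-diphenyl-7-(triisopropylsilyloxy)-1,3-benzodioxole-5-carboxylic acid
Conditions: NaClO2, NaH2PO4, 2-methyl-2-butene, t-BuOH/THF/H2O, 0 °C to rt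
Reagents that add atoms: sodium chlorite NaClO2, [Na+].[O-]Cl=O
Why: Pinnick oxidation at about pH 4 converts the aldehyde into the acid without touching the aryl silyl ether (no basic ester hydrolysis is needed), the alkene scavenging hypochlorous acid.

Step 6
Reactants: 4 2-allyl-3,5-bis(benzyloxy)phenol; 10 2,2-diphenyl-7-(triisopropylsilyloxy)-1,3-benzodioxole-5-carboxylic acid
Product: 11 2-allyl-3,5-bis(benzyloxy)phenyl 2,2-diphenyl-7-(triisopropylsilyloxy)-1,3-benzodioxole-5-carboxylate
Conditions: DCC, DMAP (cat.), CH2Cl2, 0 °C to rt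
Reagents that add atoms: none
Why: Steglich esterification, the acylpyridinium intermediate acylating the moderately hindered phenol under neutral conditions.

Step 7
Reactants: 11 2-allyl-3,5-bis(benzyloxy)phenyl 2,2-diphenyl-7-(triisopropylsilyloxy)-1,3-benzodioxole-5-carboxylate; 12 Cp2Ti(μ-Cl)(μ-CH2)AlMe2 (Tebbe reagent)
Product: 14 5,7-bis(benzyloxy)-2-[2,2-diphenyl-7-(triisopropylsilyloxy)-1,3-benzodioxol-5-yl]-4H-chromene, via acyclic enol ether 13 (not isolated)
Conditions: Cp2Ti(μ-Cl)(μ-CH2)AlMe2 (4 equiv, toluene solution), pyridine (cat.), THF, 0 to 25 °C; then reflux; aq. NaOH work-up, basic alumina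
Reagents that add atoms: none
Why: Cp2Ti=CH2, released from the reagent by pyridine/THF, adds to the aryl ester carbonyl of 11 and the oxatitanacyclobutane collapses to enol ether 13 and Cp2TiO; on heating, a further equivalent exchanges with the terminal alkene of the allyl group (ethylene is lost, so the methylene carried by 13 does not remain in 14), and the titanium alkylidene at the future C3 adds intramolecularly across the electron-rich 1,1-disubstituted enol ether, retro-[2+2] of the titanacyclobutane delivering the C2=C3 bond of 14. The closest known reaction type is the Tebbe-mediated cyclisation of olefinic esters to cyclic enol ethers (carbonyl methylenation followed by ring-closing olefin metathesis), and Tebbe methylenation of aryl benzoates to 1-aryloxystyrenes is standard. The pyran ring (ring C) is closed as a six-membered ring by metathesis, both carbons of the new bond lying inside the ring (formally 6-endo through a fused titanacyclobutane), and the ortho relationship of phenol oxygen and allyl group holds the two reacting alkenes close. No stereocentre is formed: the endocyclic C2=C3 alkene is planar, and C2 and C3 become stereogenic only in step 8. The step needs chemoselectivity for the single ester carbonyl and ring closure in preference to oligomerisation: benzyl ethers, the diaryl ketal and the aryl silyl ether are inert to the titanium carbene, dilution favours the intramolecular path, and the basic work-up preserves the acid-labile enol ether.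

Step 8
Reactants: 14 5,7-bis(benzyloxy)-2-[2,2-diphenyl-7-(triisopropylsilyloxy)-1,3-benzodioxol-5-yl]-4H-chromene; 15 monoisopinocampheylborane (IpcBH2) derived from (+)-α-pinene
Product: 17 (2R,3S)-5,7-bis(benzyloxy)-2-[2,2-diphenyl-7-(triisopropylsilyloxy)-1,3-benzodioxol-5-yl]chroman-3-ol, via chromanyl(isopinocampheyl)borane 16 (not isolated)
Conditions: IpcBH2 (filtered THF solution, prepared beforehand from its TMEDA adduct and BF3·OEt2), THF, −25 to 0 °C; then NaBO3·4H2O, THF/H2O, rt
Reagents that add atoms: sodium perborate NaBO3·4H2O, [Na+].[O-]B1OO1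
Why: Asymmetric hydroboration–oxidation: syn addition puts boron on C3 (β to O1, the less substituted carbon) and hydrogen on C2 from the same face, so aryl and boron are trans, and perborate oxidation with retention should give the 2,3-trans alcohol; the face is chosen by the isopinocampheyl group, the sense being assigned by analogy with 1-phenylcyclohexene, which this reagent converts into (1S,2R)-trans-2-phenylcyclohexanol, spatially equivalent to (2R,3S) here.

Step 9
Reactants: 17 (2R,3S)-5,7-bis(benzyloxy)-2-[2,2-diphenyl-7-(triisopropylsilyloxy)-1,3-benzodioxol-5-yl]chroman-3-ol; 18 3,4,5-tris(benzyloxy)benzoyl chloride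
Product: 20 6-[(2R,3S)-5,7-bis(benzyloxy)-3-hydroxychroman-2-yl]-2,2-diphenyl-1,3-benzodioxol-4-yl 3,4,5-tris(benzyloxy)benzoate, via tetrabutylammonium phenoxide 19 (not isolated)
Conditions: TBAF (1.0 M in THF, 1.05 equiv), THF, 0 °C; then 18 (1.1 equiv), 0 °C
Reagents that add atoms: 3,4,5-tris(benzyloxy)benzoyl chloride (18), O=C(Cl)c1cc(OCc2ccccc2)c(OCc2ccccc2)c(OCc2ccccc2)c1
Why: One-pot desilylation and O-acylation: fluoride cleaves the aryl O–Si bond and the liberated phenoxide should be acylated by a near-stoichiometric amount of acid chloride far faster than the neutral secondary C3 hydroxyl (phenoxide acylation of the Schotten–Baumann type).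

Step 10
Reactants: 20 6-[(2R,3S)-5,7-bis(benzyloxy)-3-hydroxychroman-2-yl]-2,2-diphenyl-1,3-benzodioxol-4-yl 3,4,5-tris(benzyloxy)benzoate
Product: 21 gallocatechin 3'-O-gallate, 2,3-dihydroxy-5-[(2R,3S)-3,5,7-trihydroxychroman-2-yl]phenyl 3,4,5-trihydroxybenzoate
Conditions: H2 (1 atm), Pd(OH)2/C, THF/MeOH, rt; neutral work-up
Reagents that add atoms: none
Why: Catalytic hydrogenolysis should remove the five benzyl ethers and the diphenylmethylene ketal together, while the aryl ester and the flavan C2–O1 bond survive and the neutral medium avoids 3'-to-4' acyl migration and C2 epimerisation.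

**Compound list**

1 | 3,5-bis(benzyloxy)phenol | Oc1cc(OCc2ccccc2)cc(OCc2ccccc2)c1 | starting material
2 | allyl bromide | C=CCBr | starting material
3 | 1-(allyloxy)-3,5-bis(benzyloxy)benzene | C=CCOc1cc(OCc2ccccc2)cc(OCc2ccccc2)c1 | intermediate
4 | 2-allyl-3,5-bis(benzyloxy)phenol | C=CCc1c(O)cc(OCc2ccccc2)cc1OCc1ccccc1 | intermediate
5 | 3,4,5-trihydroxybenzaldehyde | O=Cc1cc(O)c(O)c(O)c1 | starting material
6 | dichlorodiphenylmethane | ClC(Cl)(c1ccccc1)c1ccccc1 | starting material
7 | 7-hydroxy-2,2-diphenyl-1,3-benzodioxole-5-carbaldehyde | O=Cc1cc(O)c2OC(c3ccccc3)(c3ccccc3)Oc2c1 | intermediate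
8 | chlorotriisopropylsilane | CC(C)[Si](Cl)(C(C)C)C(C)C | starting material
9 | 2,2-diphenyl-7-(triisopropylsilyloxy)-1,3-benzodioxole-5-carbaldehyde | O=Cc1cc(O[Si](C(C)C)(C(C)C)C(C)C)c2OC(c3ccccc3)(c3ccccc3)Oc2c1 | intermediate
10 | 2,2-diphenyl-7-(triisopropylsilyloxy)-1,3-benzodioxole-5-carboxylic acid | OC(=O)c1cc(O[Si](C(C)C)(C(C)C)C(C)C)c2OC(c3ccccc3)(c3ccccc3)Oc2c1 | intermediate
11 | 2-allyl-3,5-bis(benzyloxy)phenyl 2,2-diphenyl-7-(triisopropylsilyloxy)-1,3-benzodioxole-5-carboxylate | C=CCc1c(OC(=O)c2cc(O[Si](C(C)C)(C(C)C)C(C)C)c3OC(c4ccccc4)(c4ccccc4)Oc3c2)cc(OCc2ccccc2)cc1OCc1ccccc1 | intermediate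
12 | Cp2Ti(μ-Cl)(μ-CH2)AlMe2 (Tebbe reagent), drawn as its two halves Cp2Ti=CH2 and Me2AlCl | C=[Ti](C1C=CC=C1)C1C=CC=C1.C[Al](C)Cl | starting material
13 | 2-allyl-3,5-bis(benzyloxy)phenyl 1-[2,2-diphenyl-7-(triisopropylsilyloxy)-1,3-benzodioxol-5-yl]vinyl ether (not isolated) | C=CCc1c(OC(=C)c2cc(O[Si](C(C)C)(C(C)C)C(C)C)c3OC(c4ccccc4)(c4ccccc4)Oc3c2)cc(OCc2ccccc2)cc1OCc1ccccc1 | intermediate
14 | 5,7-bis(benzyloxy)-2-[2,2-diphenyl-7-(triisopropylsilyloxy)-1,3-benzodioxol-5-yl]-4H-chromene | C1(c2cc(O[Si](C(C)C)(C(C)C)C(C)C)c3OC(c4ccccc4)(c4ccccc4)Oc3c2)=CCc2c(OCc3ccccc3)cc(OCc3ccccc3)cc2O1 | intermediate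
15 | monoisopinocampheylborane (IpcBH2) from (+)-α-pinene | B[C@@H]1C[C@@H]2C[C@H]([C@H]1C)C2(C)C | starting material
16 | 2,3-trans-[5,7-bis(benzyloxy)-2-arylchroman-3-yl](isopinocampheyl)borane, boron on C3 in the position later taken by the hydroxyl (not isolated) | CC(C)[Si](Oc1cc([C@H]2Oc3cc(OCc4ccccc4)cc(OCc4ccccc4)c3C[C@@H]2B[C@@H]2C[C@@H]3C[C@H]([C@H]2C)C3(C)C)cc2OC(c3ccccc3)(c3ccccc3)Oc12)(C(C)C)C(C)C | intermediate
17 | (2R,3S)-5,7-bis(benzyloxy)-2-[2,2-diphenyl-7-(triisopropylsilyloxy)-1,3-benzodioxol-5-yl]chroman-3-ol | CC(C)[Si](Oc1cc([C@H]2Oc3cc(OCc4ccccc4)cc(OCc4ccccc4)c3C[C@@H]2O)cc2OC(c3ccccc3)(c3ccccc3)Oc12)(C(C)C)C(C)C | intermediate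
18 | 3,4,5-tris(benzyloxy)benzoyl chloride | O=C(Cl)c1cc(OCc2ccccc2)c(OCc2ccccc2)c(OCc2ccccc2)c1 | starting material
19 | tetrabutylammonium 6-[(2R,3S)-5,7-bis(benzyloxy)-3-hydroxychroman-2-yl]-2,2-diphenyl-1,3-benzodioxol-4-olate (not isolated) | [O-]c1cc([C@H]2Oc3cc(OCc4ccccc4)cc(OCc4ccccc4)c3C[C@@H]2O)cc2OC(c3ccccc3)(c3ccccc3)Oc12.CCCC[N+](CCCC)(CCCC)CCCC | intermediate
20 | 6-[(2R,3S)-5,7-bis(benzyloxy)-3-hydroxychroman-2-yl]-2,2-diphenyl-1,3-benzodioxol-4-yl 3,4,5-tris(benzyloxy)benzoate | O=C(Oc1cc([C@H]2Oc3cc(OCc4ccccc4)cc(OCc4ccccc4)c3C[C@@H]2O)cc2OC(c3ccccc3)(c3ccccc3)Oc12)c1cc(OCc2ccccc2)c(OCc2ccccc2)c(OCc2ccccc2)c1 | intermediate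
21 | gallocatechin 3'-O-gallate, 2,3-dihydroxy-5-[(2R,3S)-3,5,7-trihydroxychroman-2-yl]phenyl 3,4,5-trihydroxybenzoate | O=C(Oc1cc([C@H]2Oc3cc(O)cc(O)c3C[C@@H]2O)cc(O)c1O)c1cc(O)c(O)c(O)c1 | target

**Totals.** Total step count: 10. Longest linear sequence: 8 steps (steps 3, 4, 5, 6, 7, 8, 9, 10 from compound 5).

**Steps most likely to fail**

Step 7. The second stage may stall: the titanium alkylidene may not engage the hindered, electron-rich 1,1-disubstituted enol ether, or the enol ether may hydrolyse on work-up. The fallback sets out from 11 and separates the two events. Methylenation with Cp2TiMe2 (toluene, 70 °C) should give the acyclic enol ether 13, now isolated on basic alumina. Ring-closing metathesis with the second-generation Grubbs catalyst (toluene, 70 °C) should then close the ring with a ruthenium carbene and return to the route at 14. This detour makes no compound outside the list (entry F0).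

Step 8. Facial selectivity may be poor on this oxygen-containing analogue of a 1-arylcycloalkene, and the β-aryloxy borane may suffer ring-opening β-elimination before oxidation. The fallback sets out from 14 and uses copper-catalysed enantioselective protoboration (B2pin2, CuCl, NaOtBu, DTBM-SEGPHOS, MeOH, THF, rt). Syn addition of copper to benzylic C2 and boron to C3, followed by protonation with retention, should give the 2,3-trans C3 pinacol boronate F1, a less Lewis-acidic and less elimination-prone species. The ligand enantiomer would be fixed by a pilot run. Oxidation of F1 with NaBO3·4H2O returns to the route at 17.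

Step 9. Chemoselectivity may be lost: the C3 hydroxyl may be acylated as well, or the acid chloride may be consumed by the water carried in with the fluoride, leaving the phenol unacylated. The fallback sets out from 17 and removes the competing hydroxyl first. Benzylation (NaH, BnBr, DMF, 0 °C) should give the 3-O-benzyl ether F2. TBAF in THF then frees the phenol F3, and acylation with 18 (Et3N, DMAP, CH2Cl2) gives the fully protected ester F4. Hydrogenolysis under the conditions of step 10 removes the extra benzyl group with the others and comes back to the route at the target 21.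

**Further compounds**

F0 | step 7 | none | none
F1 | step 8 | 2,3-trans-2-{5,7-bis(benzyloxy)-2-[2,2-diphenyl-7-(triisopropylsilyloxy)-1,3-benzodioxol-5-yl]chroman-3-yl}-4,4,5,5-tetramethyl-1,3,2-dioxaborolane, boron in the position of the later hydroxyl | CC(C)[Si](Oc1cc([C@H]2Oc3cc(OCc4ccccc4)cc(OCc4ccccc4)c3C[C@@H]2B2OC(C)(C)C(C)(C)O2)cc2OC(c3ccccc3)(c3ccccc3)Oc12)(C(C)C)C(C)C
F2 | step 9 | (2R,3S)-3,5,7-tris(benzyloxy)-2-[2,2-diphenyl-7-(triisopropylsilyloxy)-1,3-benzodioxol-5-yl]chroman | CC(C)[Si](Oc1cc([C@H]2Oc3cc(OCc4ccccc4)cc(OCc4ccccc4)c3C[C@@H]2OCc2ccccc2)cc2OC(c3ccccc3)(c3ccccc3)Oc12)(C(C)C)C(C)C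
F3 | step 9 | 6-[(2R,3S)-3,5,7-tris(benzyloxy)chroman-2-yl]-2,2-diphenyl-1,3-benzodioxol-4-ol | Oc1cc([C@H]2Oc3cc(OCc4ccccc4)cc(OCc4ccccc4)c3C[C@@H]2OCc2ccccc2)cc2OC(c3ccccc3)(c3ccccc3)Oc12
F4 | step 9 | 6-[(2R,3S)-3,5,7-tris(benzyloxy)chroman-2-yl]-2,2-diphenyl-1,3-benzodioxol-4-yl 3,4,5-tris(benzyloxy)benzoate | O=C(Oc1cc([C@H]2Oc3cc(OCc4ccccc4)cc(OCc4ccccc4)c3C[C@@H]2OCc2ccccc2)cc2OC(c3ccccc3)(c3ccccc3)Oc12)c1cc(OCc2ccccc2)c(OCc2ccccc2)c(OCc2ccccc2)c1
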